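**Plan**

1. Cuts: first the aryl–vinyl bond of the stilbene (Heck), then the C2–C3 bond of each of the three 2,3-diaryl-2,3-dihydrobenzofuran rings. These are ring U (fused to the styryl-bearing resorcinol ring), ring M (fused to the 1,2,4-trisubstituted ring) and ring L (fused to the second resorcinol ring, at the chain end). Each goes back to a diaryl ketone hydrazone with an ortho aryl–O–CH2–aryl ether; the aryl–C3 bond joining rings L and M goes back to aryllithium plus aldehyde.
2. Enabling feature: in every furan ring C3 is doubly benzylic (a diaryl carbene position) and C2 is an O-benzylic CH between O1 and a 4-oxyphenyl ring. A carbene at C3 therefore sits 1,5 to a hydridic ArO–CH2–Ar hydrogen.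
3. Forward: one 2-bromo-6-hydroxybenzophenone is made once and used twice. Ring L is closed first, its aryl bromide is lithiated and added to a salicylaldehyde ether, ring M is closed, a Mitsunobu ether link brings in the second benzophenone, ring U is closed; then demethylation, acetylation, Heck coupling and deacetylation.
4. Stereochemistry: each C3 (R) comes from the chiral dirhodium carboxylate in the C–H insertion, which gives 2,3-cis rings. Each C2 is then funnelled to the trans (R) configuration by reversible ionization of its O-benzylic bond in the BBr3 step. The E-alkene comes from the Heck reaction.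

Key step: step 6

Remark (assumption): Rh2(R-PTAD)4, dirhodium tetrakis[(R)-(1-adamantyl)(phthalimido)acetate], is taken by analogy to deliver the (3R) series; should the sense prove opposite, Rh2(S-PTAD)4 is used in steps 6, 12 and 16.
Abbreviations: PMB = 4-methoxybenzyl, TBS = tert-butyldimethylsilyl, DIAD = diisopropyl azodicarboxylate, DMAP = 4-(dimethylamino)pyridine.

**Route**

Step 1
Reactants: 1 2-bromo-4,6-dimethoxybenzaldehyde; 2 (3,5-dimethoxyphenyl)magnesium chloride
Product: 3 (2-bromo-4,6-dimethoxyphenyl)(3,5-dimethoxyphenyl)methanol (racemic)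
Conditions: THF, 0 °C to rt; then H2O
Reagents that add atoms: none
Why: Grignard addition of the arylmagnesium chloride to the aldehyde, the aryl bromide being inert to an arylmagnesium halide at this temperature; the racemic carbinol center is removed in step 2.

Step 2
Reactants: 3 (2-bromo-4,6-dimethoxyphenyl)(3,5-dimethoxyphenyl)methanol
Product: 4 (2-bromo-4,6-dimethoxyphenyl)(3,5-dimethoxyphenyl)methanone
Conditions: Dess–Martin periodinane, CH2Cl2, 0 °C to rt
Reagents that add atoms: none
Why: Dess–Martin oxidation of the doubly benzylic secondary alcohol to the diaryl ketone under near-neutral conditions that leave the aryl bromide and methyl ethers untouched.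

Step 3
Reactants: 4 (2-bromo-4,6-dimethoxyphenyl)(3,5-dimethoxyphenyl)methanone
Product: 5 (2-bromo-6-hydroxy-4-methoxyphenyl)(3,5-dimethoxyphenyl)methanone
Conditions: BCl3 (1.5 equiv), CH2Cl2, −78 to 0 °C; then H2O
Reagents that add atoms: none
Why: Chelation-controlled demethylation, in which BCl3 bridges the ketone oxygen and the ortho methoxy oxygen so that only the methyl ether ortho to the carbonyl is cleaved while the meta- and para-placed methoxy groups stay.

Step 4
Reactants: 5 (2-bromo-6-hydroxy-4-methoxyphenyl)(3,5-dimethoxyphenyl)methanone; 6 4-methoxybenzyl chloride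
Product: 7 {2-bromo-4-methoxy-6-[(4-methoxybenzyl)oxy]phenyl}(3,5-dimethoxyphenyl)methanone
Conditions: K2CO3, KI (cat.), DMF, 60 °C
Reagents that add atoms: none
Why: Williamson ether synthesis at the only acidic site, the hydrogen-bonded phenol, installs the ArO–CH2–Ar unit whose CH2 becomes C2 of ring L.

Step 5
Reactants: 7 {2-bromo-4-methoxy-6-[(4-methoxybenzyl)oxy]phenyl}(3,5-dimethoxyphenyl)methanone
Product: 8 hydrazone of 7 (E/Z mixture)
Conditions: N2H4·H2O (20 equiv), AcOH (cat.), n-BuOH, 110 °C, sealed tube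
Reagents that add atoms: hydrazine, NN
Why: Acid-catalysed condensation of the diaryl ketone with excess hydrazine, forced by temperature because the carbonyl carries two ortho substituents; ethers and the electron-rich aryl bromide are inert to hydrazine, and both hydrazone isomers give the same diazoalkane.

Step 6
Reactants: 8 hydrazone of 7
Product: 10 (2S,3R)-4-bromo-3-(3,5-dimethoxyphenyl)-6-methoxy-2-(4-methoxyphenyl)-2,3-dihydro-1-benzofuran (2,3-cis), via diazoalkane 9 (not isolated)
Conditions: MnO2, CH2Cl2, 0 °C, filter; then Rh2(R-PTAD)4 (1 mol %), CH2Cl2, −20 °C to rt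
Reagents that add atoms: none
Why: MnO2 dehydrogenates the hydrazone to diaryldiazomethane 9, which loses N2 on the dirhodium catalyst to give a donor/donor carbene at the future C3; this carbon abstracts hydride from the 1,5-related O-benzylic CH2 of the 4-methoxybenzyl ether (activated by the ether oxygen and the p-anisyl ring) and the short-lived oxocarbenium/benzylrhodium zwitterion collapses to the C2–C3 bond, a formal 1,5 C–H insertion. The closest known reaction type is the enantioselective intramolecular C–H insertion of donor/donor rhodium carbenes derived from 2-(benzyloxy)benzophenone hydrazones, which gives 2,3-diaryl-2,3-dihydrobenzofurans. One ring is closed, the five-membered furan ring L, by a 1,5-insertion whose C–C bond-forming event is a 5-endo-trig collapse onto the oxocarbenium carbon. C3 (R) is controlled by the chiral carboxylate ligands of Rh2(R-PTAD)4, which select the carbene face that receives hydride, and C2 (S, cis to the C3 aryl group) by collapse of the ion pair faster than bond rotation; C2 is deliberately left cis and is equilibrated to trans in step 17. The step needs 1,5-insertion to outrun azine formation and attack on other C–H bonds: the ether CH2 is the only C–H that can reach the carbene through a five-membered transition state, the two ortho substituents (Br and OCH2Ar) shield the carbene from bimolecular capture by diazoalkane, and the methoxy groups sit meta or para on rings from which no small ring can close.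

Step 7
Reactants: 11 2-hydroxy-5-(hydroxymethyl)benzaldehyde; 6 4-methoxybenzyl chloride
Product: 12 5-(hydroxymethyl)-2-[(4-methoxybenzyl)oxy]benzaldehyde
Conditions: K2CO3, DMF, rt
Reagents that add atoms: none
Why: Williamson etherification selective for the phenol, since K2CO3 deprotonates only the phenol and not the benzylic alcohol; this CH2 becomes C2 of ring M.

Step 8
Reactants: 12 5-(hydroxymethyl)-2-[(4-methoxybenzyl)oxy]benzaldehyde
Product: 13 5-{[(tert-butyldimethylsilyl)oxy]methyl}-2-[(4-methoxybenzyl)oxy]benzaldehyde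
Conditions: TBSCl, imidazole, CH2Cl2, rt
Reagents that add atoms: tert-butyldimethylsilyl chloride, CC(C)(C)[Si](C)(C)Cl
Why: Silyl ether formation masks the primary alcohol against the organolithium and hydrazine steps that follow.

Step 9
Reactants: 10 (2S,3R)-4-bromo-3-(3,5-dimethoxyphenyl)-6-methoxy-2-(4-methoxyphenyl)-2,3-dihydro-1-benzofuran; 13 5-{[(tert-butyldimethylsilyl)oxy]methyl}-2-[(4-methoxybenzyl)oxy]benzaldehyde
Product: 15 diaryl carbinol joining C4 of ring L to the salicylaldehyde carbon (both carbinol epimers), via aryllithium 14 (not isolated)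
Conditions: n-BuLi (1.05 equiv), THF, −78 °C; then 13, −78 to −40 °C; then H2O
Reagents that add atoms: none
Why: Bromine–lithium exchange followed by 1,2-addition of the aryllithium to the aldehyde, the exchange at −78 °C being faster than deprotonation at the benzylic C2 and C3 positions; the carbinol center formed is removed in step 10.

Step 10
Reactants: 15 diaryl carbinol
Product: 16 diaryl ketone (ring L C4–C(=O)–aryl)
Conditions: Dess–Martin periodinane, CH2Cl2, 0 °C to rt
Reagents that add atoms: none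
Why: Dess–Martin oxidation of the only free alcohol, a doubly benzylic carbinol, to the ketone without touching the silyl ether or the cis ring L.

Step 11
Reactants: 16 diaryl ketone
Product: 17 hydrazone of 16 (E/Z mixture)
Conditions: N2H4·H2O (10 equiv), AcOH (cat.), EtOH, 85 °C
Reagents that add atoms: hydrazine, NN
Why: Acid-catalysed hydrazone formation at a ketone with one ortho substituent on each ring; the alkyl silyl ether and the aryl ethers are stable to hydrazine.

Step 12
Reactants: 17 hydrazone of 16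
Product: 19 silyl ether carrying rings L and M (each 2S,3R and 2,3-cis), via diazoalkane 18 (not isolated)
Conditions: MnO2, CH2Cl2, 0 °C, filter; then Rh2(R-PTAD)4 (1 mol %), CH2Cl2, −20 °C to rt
Reagents that add atoms: none
Why: Hydrazone oxidation and rhodium-carbene 1,5 C–H insertion into the O-benzylic CH2 of the 4-methoxybenzyl ether close furan ring M; C3 (R) should be set by the same catalyst enantiomer in the same sense as in step 6 (catalyst control over the remote ring L centers) and C2 arises cis (S), while the C2–H of ring L cannot be reached without an impossible bridged ring.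

Step 13
Reactants: 19 silyl ether carrying rings L and M
Product: 20 benzylic alcohol, [ring M C5]–CH2OH
Conditions: TBAF, THF, 0 °C
Reagents that add atoms: none
Why: Fluoride-mediated silyl ether cleavage (Si–F bond formation) frees the primary benzylic alcohol without touching the aryl ethers or the ring stereocenters.

Step 14
Reactants: 20 benzylic alcohol; 5 (2-bromo-6-hydroxy-4-methoxyphenyl)(3,5-dimethoxyphenyl)methanone
Product: 21 aryl benzyl ether ketone (second benzophenone linked through O–CH2 to C5 of ring M)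
Conditions: PPh3, DIAD, THF, 0 °C to rt
Reagents that add atoms: none
Why: Mitsunobu etherification, in which the acidic hydrogen-bonded phenol of 5 displaces the activated primary benzylic alcohol, avoids isolating a labile p-alkoxybenzyl halide; this CH2 becomes C2 of ring U.

Step 15
Reactants: 21 aryl benzyl ether ketone
Product: 22 hydrazone of 21 (E/Z mixture)
Conditions: N2H4·H2O (20 equiv), AcOH (cat.), n-BuOH, 110 °C, sealed tube
Reagents that add atoms: hydrazine, NN
Why: Same forced acid-catalysed condensation as in step 5 on the same doubly ortho-substituted benzophenone type; rings L and M are stable to hydrazine.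

Step 16
Reactants: 22 hydrazone of 21
Product: 24 bromo octamethyl ether with rings L, M and U (each 2S,3R and 2,3-cis), via diazoalkane 23 (not isolated)
Conditions: MnO2, CH2Cl2, 0 °C, filter; then Rh2(R-PTAD)4 (1 mol %), CH2Cl2, −20 °C to rt
Reagents that add atoms: none
Why: Third hydrazone oxidation and rhodium-carbene 1,5 C–H insertion, now into the ArO–CH2–aryl hydrogen para to the ring M oxygen, closes furan ring U with C3 (R) from the catalyst and C2 cis (S); the bromine is kept as the handle for the stilbene because an ortho styryl group would be attacked by the carbene.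

Step 17
Reactants: 24 bromo octamethyl ether (all rings cis)
Product: 25 bromo octaphenol with rings L, M and U all (2R,3R) trans
Conditions: BBr3 (30 equiv), CH2Cl2, −78 °C to rt; then H2O
Reagents that add atoms: none
Why: Lewis-acid demethylation of all eight aryl methyl ethers, during which each O-benzylic C2–O bond ionizes reversibly (cation stabilized by the para oxygen of its aryl group) and recloses to the thermodynamically preferred 2,3-trans ring, so the three cis rings should converge on the all-trans array while the non-ionizing C3 centers keep the configuration set by the catalyst.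

Step 18
Reactants: 25 bromo octaphenol
Product: 26 bromo octaacetate
Conditions: Ac2O, pyridine, DMAP (cat.), rt
Reagents that add atoms: acetic anhydride, CC(=O)OC(C)=O
Why: DMAP-catalysed acetylation of all eight phenols protects them from oxidation and from phenoxide formation under the basic palladium conditions.

Step 19
Reactants: 26 bromo octaacetate; 27 4-ethenylphenyl acetate
Product: 28 nonaacetate of the target (E-stilbene)
Conditions: Pd2(dba)3 (2.5 mol %), [HP(t-Bu)3]BF4 (10 mol %), Cy2NMe, 1,4-dioxane, 80 °C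
Reagents that add atoms: none
Why: Mizoroki–Heck reaction of the hindered aryl bromide with the styrene under zerovalent palladium/tri-tert-butylphosphine catalysis, where syn-insertion and syn-β-hydride elimination give the E-alkene; the stilbene is installed only now because under the acid of step 17 it would cyclize onto the neighbouring resorcinol ring.

Step 20
Reactants: 28 nonaacetate
Product: 29 target compound
Conditions: K2CO3 (cat.), MeOH, 0 °C to rt; then Dowex 50W (H+ form)
Reagents that add atoms: none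
Why: Base-catalysed transesterification (Zemplén-type methanolysis) removes the nine aryl acetates under conditions too mild to open the furan rings, epimerize C3 or isomerize the stilbene.

**Compound list**

1 | 2-bromo-4,6-dimethoxybenzaldehyde | O=Cc1c(Br)cc(OC)cc1OC | starting material
2 | (3,5-dimethoxyphenyl)magnesium chloride (THF solution) | COc1cc(OC)cc([Mg]Cl)c1 | starting material
3 | (2-bromo-4,6-dimethoxyphenyl)(3,5-dimethoxyphenyl)methanol (racemic) | OC(c1cc(OC)cc(OC)c1)c1c(Br)cc(OC)cc1OC | intermediate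
4 | (2-bromo-4,6-dimethoxyphenyl)(3,5-dimethoxyphenyl)methanone | O=C(c1cc(OC)cc(OC)c1)c1c(Br)cc(OC)cc1OC | intermediate
5 | (2-bromo-6-hydroxy-4-methoxyphenyl)(3,5-dimethoxyphenyl)methanone | O=C(c1cc(OC)cc(OC)c1)c1c(Br)cc(OC)cc1O | intermediate
6 | 4-methoxybenzyl chloride | COc1ccc(CCl)cc1 | starting material
7 | {2-bromo-4-methoxy-6-[(4-methoxybenzyl)oxy]phenyl}(3,5-dimethoxyphenyl)methanone | O=C(c1cc(OC)cc(OC)c1)c1c(Br)cc(OC)cc1OCc1ccc(OC)cc1 | intermediate
8 | hydrazone of 7 (E/Z mixture) | NN=C(c1cc(OC)cc(OC)c1)c1c(Br)cc(OC)cc1OCc1ccc(OC)cc1 | intermediate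
9 | 1-bromo-2-[diazo(3,5-dimethoxyphenyl)methyl]-5-methoxy-3-[(4-methoxybenzyl)oxy]benzene | [N-]=[N+]=C(c1cc(OC)cc(OC)c1)c1c(Br)cc(OC)cc1OCc1ccc(OC)cc1 | intermediate
10 | (2S,3R)-4-bromo-3-(3,5-dimethoxyphenyl)-6-methoxy-2-(4-methoxyphenyl)-2,3-dihydro-1-benzofuran (2,3-cis) | Brc1cc(OC)cc2c1[C@@H](c1cc(OC)cc(OC)c1)[C@@H](c1ccc(OC)cc1)O2 | intermediate
11 | 2-hydroxy-5-(hydroxymethyl)benzaldehyde | O=Cc1cc(CO)ccc1O | starting material
12 | 5-(hydroxymethyl)-2-[(4-methoxybenzyl)oxy]benzaldehyde | O=Cc1cc(CO)ccc1OCc1ccc(OC)cc1 | intermediate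
13 | 5-{[(tert-butyldimethylsilyl)oxy]methyl}-2-[(4-methoxybenzyl)oxy]benzaldehyde | O=Cc1cc(CO[Si](C)(C)C(C)(C)C)ccc1OCc1ccc(OC)cc1 | intermediate
14 | [(2S,3R)-3-(3,5-dimethoxyphenyl)-6-methoxy-2-(4-methoxyphenyl)-2,3-dihydro-1-benzofuran-4-yl]lithium | [Li]c1cc(OC)cc2c1[C@@H](c1cc(OC)cc(OC)c1)[C@@H](c1ccc(OC)cc1)O2 | intermediate
15 | {5-{[(tert-butyldimethylsilyl)oxy]methyl}-2-[(4-methoxybenzyl)oxy]phenyl}[(2S,3R)-3-(3,5-dimethoxyphenyl)-6-methoxy-2-(4-methoxyphenyl)-2,3-dihydro-1-benzofuran-4-yl]methanol (both carbinol epimers) | OC(c1cc(CO[Si](C)(C)C(C)(C)C)ccc1OCc1ccc(OC)cc1)c1cc(OC)cc2c1[C@@H](c1cc(OC)cc(OC)c1)[C@@H](c1ccc(OC)cc1)O2 | intermediate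
16 | {5-{[(tert-butyldimethylsilyl)oxy]methyl}-2-[(4-methoxybenzyl)oxy]phenyl}[(2S,3R)-3-(3,5-dimethoxyphenyl)-6-methoxy-2-(4-methoxyphenyl)-2,3-dihydro-1-benzofuran-4-yl]methanone | O=C(c1cc(CO[Si](C)(C)C(C)(C)C)ccc1OCc1ccc(OC)cc1)c1cc(OC)cc2c1[C@@H](c1cc(OC)cc(OC)c1)[C@@H](c1ccc(OC)cc1)O2 | intermediate
17 | hydrazone of 16 (E/Z mixture) | NN=C(c1cc(CO[Si](C)(C)C(C)(C)C)ccc1OCc1ccc(OC)cc1)c1cc(OC)cc2c1[C@@H](c1cc(OC)cc(OC)c1)[C@@H](c1ccc(OC)cc1)O2 | intermediate
18 | diazoalkane from 17 (C=N2 in place of C=N–NH2) | [N-]=[N+]=C(c1cc(CO[Si](C)(C)C(C)(C)C)ccc1OCc1ccc(OC)cc1)c1cc(OC)cc2c1[C@@H](c1cc(OC)cc(OC)c1)[C@@H](c1ccc(OC)cc1)O2 | intermediate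
19 | tert-butyl{[(2S,3R)-3-[(2S,3R)-3-(3,5-dimethoxyphenyl)-6-methoxy-2-(4-methoxyphenyl)-2,3-dihydro-1-benzofuran-4-yl]-2-(4-methoxyphenyl)-2,3-dihydro-1-benzofuran-5-yl]methoxy}dimethylsilane (both rings 2,3-cis) | CC(C)(C)[Si](C)(C)OCc1ccc2c(c1)[C@@H](c1cc(OC)cc3c1[C@@H](c1cc(OC)cc(OC)c1)[C@@H](c1ccc(OC)cc1)O3)[C@@H](c1ccc(OC)cc1)O2 | intermediate
20 | [(2S,3R)-3-[(2S,3R)-3-(3,5-dimethoxyphenyl)-6-methoxy-2-(4-methoxyphenyl)-2,3-dihydro-1-benzofuran-4-yl]-2-(4-methoxyphenyl)-2,3-dihydro-1-benzofuran-5-yl]methanol | OCc1ccc2c(c1)[C@@H](c1cc(OC)cc3c1[C@@H](c1cc(OC)cc(OC)c1)[C@@H](c1ccc(OC)cc1)O3)[C@@H](c1ccc(OC)cc1)O2 | intermediate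
21 | {2-bromo-4-methoxy-6-({(2S,3R)-3-[(2S,3R)-3-(3,5-dimethoxyphenyl)-6-methoxy-2-(4-methoxyphenyl)-2,3-dihydro-1-benzofuran-4-yl]-2-(4-methoxyphenyl)-2,3-dihydro-1-benzofuran-5-yl}methoxy)phenyl}(3,5-dimethoxyphenyl)methanone | O=C(c1cc(OC)cc(OC)c1)c1c(Br)cc(OC)cc1OCc1ccc2c(c1)[C@@H](c1cc(OC)cc3c1[C@@H](c1cc(OC)cc(OC)c1)[C@@H](c1ccc(OC)cc1)O3)[C@@H](c1ccc(OC)cc1)O2 | intermediate
22 | hydrazone of 21 (E/Z mixture) | NN=C(c1cc(OC)cc(OC)c1)c1c(Br)cc(OC)cc1OCc1ccc2c(c1)[C@@H](c1cc(OC)cc3c1[C@@H](c1cc(OC)cc(OC)c1)[C@@H](c1ccc(OC)cc1)O3)[C@@H](c1ccc(OC)cc1)O2 | intermediate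
23 | diazoalkane from 22 (C=N2 in place of C=N–NH2) | [N-]=[N+]=C(c1cc(OC)cc(OC)c1)c1c(Br)cc(OC)cc1OCc1ccc2c(c1)[C@@H](c1cc(OC)cc3c1[C@@H](c1cc(OC)cc(OC)c1)[C@@H](c1ccc(OC)cc1)O3)[C@@H](c1ccc(OC)cc1)O2 | intermediate
24 | (2S,3R)-4-bromo-3-(3,5-dimethoxyphenyl)-6-methoxy-2-{(2S,3R)-3-[(2S,3R)-3-(3,5-dimethoxyphenyl)-6-methoxy-2-(4-methoxyphenyl)-2,3-dihydro-1-benzofuran-4-yl]-2-(4-methoxyphenyl)-2,3-dihydro-1-benzofuran-5-yl}-2,3-dihydro-1-benzofuran (all three rings 2,3-cis) | Brc1cc(OC)cc2c1[C@@H](c1cc(OC)cc(OC)c1)[C@@H](c1ccc3c(c1)[C@@H](c1cc(OC)cc4c1[C@@H](c1cc(OC)cc(OC)c1)[C@@H](c1ccc(OC)cc1)O4)[C@@H](c1ccc(OC)cc1)O3)O2 | intermediate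
25 | 5-[(2R,3R)-4-bromo-2-{(2R,3R)-3-[(2R,3R)-3-(3,5-dihydroxyphenyl)-6-hydroxy-2-(4-hydroxyphenyl)-2,3-dihydro-1-benzofuran-4-yl]-2-(4-hydroxyphenyl)-2,3-dihydro-1-benzofuran-5-yl}-6-hydroxy-2,3-dihydro-1-benzofuran-3-yl]benzene-1,3-diol (all three rings 2,3-trans) | Brc1cc(O)cc2c1[C@@H](c1cc(O)cc(O)c1)[C@H](c1ccc3c(c1)[C@@H](c1cc(O)cc4c1[C@@H](c1cc(O)cc(O)c1)[C@H](c1ccc(O)cc1)O4)[C@H](c1ccc(O)cc1)O3)O2 | intermediate
26 | octaacetate of 25 | Brc1cc(OC(C)=O)cc2c1[C@@H](c1cc(OC(C)=O)cc(OC(C)=O)c1)[C@H](c1ccc3c(c1)[C@@H](c1cc(OC(C)=O)cc4c1[C@@H](c1cc(OC(C)=O)cc(OC(C)=O)c1)[C@H](c1ccc(OC(C)=O)cc1)O4)[C@H](c1ccc(OC(C)=O)cc1)O3)O2 | intermediate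
27 | 4-ethenylphenyl acetate (4-acetoxystyrene) | C=Cc1ccc(OC(C)=O)cc1 | starting material
28 | nonaacetate of 29 (E-alkene, all rings 2R,3R) | CC(=O)Oc1ccc(/C=C/c2cc(OC(C)=O)cc3c2[C@@H](c2cc(OC(C)=O)cc(OC(C)=O)c2)[C@H](c2ccc4c(c2)[C@@H](c2cc(OC(C)=O)cc5c2[C@@H](c2cc(OC(C)=O)cc(OC(C)=O)c2)[C@H](c2ccc(OC(C)=O)cc2)O5)[C@H](c2ccc(OC(C)=O)cc2)O4)O3)cc1 | intermediate
29 | 5-[(2R,3R)-2-{(2R,3R)-3-[(2R,3R)-3-(3,5-dihydroxyphenyl)-6-hydroxy-2-(4-hydroxyphenyl)-2,3-dihydro-1-benzofuran-4-yl]-2-(4-hydroxyphenyl)-2,3-dihydro-1-benzofuran-5-yl}-6-hydroxy-4-[(E)-2-(4-hydroxyphenyl)ethenyl]-2,3-dihydro-1-benzofuran-3-yl]benzene-1,3-diol | Oc1ccc(/C=C/c2cc(O)cc3c2[C@@H](c2cc(O)cc(O)c2)[C@H](c2ccc4c(c2)[C@@H](c2cc(O)cc5c2[C@@H](c2cc(O)cc(O)c2)[C@H](c2ccc(O)cc2)O5)[C@H](c2ccc(O)cc2)O4)O3)cc1 | target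

**Step count and risks**

Total step count: 20. Longest linear sequence: 18 steps (steps 1–6 and 9–20); steps 7–8 form a two-step side branch.

Steps most likely to fail:

Step 6. The carbene-bearing ring carries two ortho substituents and may twist out of the catalyst pocket, so the process at risk is loss of facial control at C3, or capture of the carbene by diazoalkane (azine formation) before insertion. Fallback: starting from 7, irradiation (350 nm, benzene) should trigger a Norrish–Yang cyclization, in which the triplet ketone abstracts the same O-benzylic hydrogen and the 1,5-biradical closes the C2–C3 bond, giving 4-bromo-3-(3,5-dimethoxyphenyl)-6-methoxy-2-(4-methoxyphenyl)-2,3-dihydro-1-benzofuran-3-ol F2. Ionic deoxygenation (Et3SiH, BF3·OEt2, CH2Cl2, −78 °C), with hydride expected to add to the diaryl cation anti to the C2 aryl group, should give the racemic cis bromide, that is 10 together with its mirror image, the (2R,3S)-bromide F3. Preparative chromatography on a chiral stationary phase then returns to the route at 10.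

Step 5 (the same process threatens step 15). The condensation may stall at the doubly ortho-substituted carbonyl, or hydrazine may attack the C–Br bond (indazole formation) under the forcing conditions. Fallback: starting from 7, silyl-hydrazone transfer with 1,2-bis(tert-butyldimethylsilyl)hydrazine and Sc(OTf)3 (cat., neat, 100 °C) should give the N-(tert-butyldimethylsilyl)hydrazone of 7, F1. Oxidation of F1 with (difluoroiodo)benzene and 2-chloropyridine (CH2Cl2, −78 °C to rt) gives diazoalkane 9 directly, where the route is rejoined before the rhodium catalyst is added.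

Step 17. During the long exposure to excess Lewis acid the ring-opened O-benzylic cations may be captured irreversibly, for example by Friedel–Crafts attack of a neighbouring resorcinol ring to form a seven-membered ring, or bromide-opened rings may fail to reclose. Fallback: the two tasks are separated. Starting from 24, brief treatment with CF3CO2H (cat.) in CH2Cl2 at 0 °C equilibrates the three C2 centers at the methyl ether stage to the all-trans (2R,3R) bromo octamethyl ether F4. Nucleophilic demethylation with NaSEt in DMF at 130 °C (SN2 at the methyl carbons, no cationic intermediates) then gives 25, where the route is rejoined.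

Further compounds
F1 | step 5 | N-(tert-butyldimethylsilyl)hydrazone of 7 | CC(C)(C)[Si](C)(C)NN=C(c1cc(OC)cc(OC)c1)c1c(Br)cc(OC)cc1OCc1ccc(OC)cc1
F2 | step 6 | 4-bromo-3-(3,5-dimethoxyphenyl)-6-methoxy-2-(4-methoxyphenyl)-2,3-dihydro-1-benzofuran-3-ol (racemic, both diastereomers) | OC1(c2cc(OC)cc(OC)c2)c2c(Br)cc(OC)cc2OC1c1ccc(OC)cc1
F3 | step 6 | (2R,3S)-4-bromo-3-(3,5-dimethoxyphenyl)-6-methoxy-2-(4-methoxyphenyl)-2,3-dihydro-1-benzofuran (mirror image of 10; with 10 it makes up the racemic cis bromide) | Brc1cc(OC)cc2c1[C@H](c1cc(OC)cc(OC)c1)[C@H](c1ccc(OC)cc1)O2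
F4 | step 17 | (2R,3R)-4-bromo-3-(3,5-dimethoxyphenyl)-6-methoxy-2-{(2R,3R)-3-[(2R,3R)-3-(3,5-dimethoxyphenyl)-6-methoxy-2-(4-methoxyphenyl)-2,3-dihydro-1-benzofuran-4-yl]-2-(4-methoxyphenyl)-2,3-dihydro-1-benzofuran-5-yl}-2,3-dihydro-1-benzofuran (all three rings 2,3-trans) | Brc1cc(OC)cc2c1[C@@H](c1cc(OC)cc(OC)c1)[C@H](c1ccc3c(c1)[C@@H](c1cc(OC)cc4c1[C@@H](c1cc(OC)cc(OC)c1)[C@H](c1ccc(OC)cc1)O4)[C@H](c1ccc(OC)cc1)O3)O2
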